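## Retrosynthetic overview
- Only the purchased indole ring of 6-bromoindole 1 ends up in the product. No lasting ring is built and there is no stereocentre.
- C3–C(O) bond: uncatalysed glyoxylation of 1 with oxalyl chloride 2 gives acid chloride 3.
- O-acylation of salicylaldehyde 4 with 3 gives the 2-formylphenyl ester 5, which places an aldehyde anchor next to the acyl group.
- Key disconnection, amide N1–C(O): 5 acylates unprotected spermidine 6 through a temporary hexahydropyrimidine ring (aminal 7, then N-acyl aminal 8).
- Aqueous acid opens that temporary ring, the only ring formed in the route, and releases didemnidine B 9.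

Assumption: the target SMILES contains no stereocentre, so the compound is achiral and no configuration has to be set. The spermidine nitrogens are called N1 (aminopropyl end), N4 (secondary) and N8 (aminobutyl end). The target is the N1-acyl isomer.

## Route

Step 1
Reactants: 1 6-bromo-1H-indole; 2 oxalyl chloride
Product: 3 2-(6-bromo-1H-indol-3-yl)-2-oxoacetyl chloride
Conditions: 2 (1.2 equiv), Et2O, 0 °C to rt, 2 h; filter the yellow solid, wash with cold Et2O, dry in vacuo
Reagents that add atoms: none
Why: Speeter–Anthony-type uncatalysed Friedel–Crafts acylation, in which the enamine-like C3 of the indole attacks oxalyl chloride and the acid chloride precipitates, which stops a second acylation and removes excess 2.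

Step 2
Reactants: 3 2-(6-bromo-1H-indol-3-yl)-2-oxoacetyl chloride; 4 salicylaldehyde
Product: 5 2-formylphenyl 2-(6-bromo-1H-indol-3-yl)-2-oxoacetate
Conditions: 4 (1.05 equiv), Et3N (1.05 equiv), THF, 0 °C to rt, 1 h; cold aq citric acid wash, triturate (Et2O/hexane)
Reagents that add atoms: none
Why: Base-mediated O-acylation of a phenol by an acid chloride (nucleophilic acyl substitution), which is clean because the glyoxylyl unit has no α-hydrogen (no ketene, no coumarin-type condensation with the ortho aldehyde) and Et3N does not deprotonate the 3-acylindole N–H.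

Step 3
Reactants: 5 2-formylphenyl 2-(6-bromo-1H-indol-3-yl)-2-oxoacetate; 6 spermidine
Product: 9 didemnidine B, via aminal ester 7 (not isolated), via N-acyl aminal 8 (not isolated)
Conditions: 6 (1.3 equiv), pyridine/AcOH (1:1 mol/mol), 0.05 M, rt, 6 h; evaporate; 1 M aq HCl/THF (1:1), rt, 1 h; Et2O wash; aq NaOH to pH 11, extract CHCl3/i-PrOH (3:1)
Reagents that add atoms: none
Why: Proposed new method: aminal-capture ligation on an unprotected polyamine, in which the acidic buffer keeps all three nitrogens protonated so direct aminolysis of the aryl ester is slow, the aldehyde of 5 condenses reversibly and only the 1,3-diamine pair N1/N4 can close a six-membered hexahydropyrimidine (7; N4/N8 would need a seven-membered ring and N8 alone gives only a reversible imine with no N–H), this ring makes N4 tertiary and, because a geminal diamine takes up only one proton in this medium, leaves the ring N1–H with a free lone pair held beside the ester carbonyl for an irreversible O-to-N acyl shift through a six-membered transition state (8), and aqueous acid then ionises the benzylic N-acyl aminal (protonated N4 leaves, assisted by the ortho-hydroxyphenyl group) so that water releases 9 and erases the racemic aminal carbon; the closest known reaction type is serine/threonine ligation of salicylaldehyde esters (oxazolidine capture, O-to-N shift, acidolysis), transferred here from a 1,2-amino alcohol to a 1,3-diamine.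

## Compound list
1 | 6-bromo-1H-indole | Brc1ccc2cc[nH]c2c1 | starting material
2 | oxalyl chloride | O=C(Cl)C(=O)Cl | starting material
3 | 2-(6-bromo-1H-indol-3-yl)-2-oxoacetyl chloride | O=C(Cl)C(=O)c1c[nH]c2cc(Br)ccc12 | intermediate
4 | salicylaldehyde (2-hydroxybenzaldehyde) | O=Cc1ccccc1O | starting material
5 | 2-formylphenyl 2-(6-bromo-1H-indol-3-yl)-2-oxoacetate | O=Cc1ccccc1OC(=O)C(=O)c1c[nH]c2cc(Br)ccc12 | intermediate
6 | spermidine (N-(3-aminopropyl)butane-1,4-diamine) | NCCCCNCCCN | starting material
7 | 2-[1-(4-aminobutyl)hexahydropyrimidin-2-yl]phenyl 2-(6-bromo-1H-indol-3-yl)-2-oxoacetate (racemic at ring C2, not isolated) | NCCCCN1CCCNC1c1ccccc1OC(=O)C(=O)c1c[nH]c2cc(Br)ccc12 | intermediate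
8 | 1-[3-(4-aminobutyl)-2-(2-hydroxyphenyl)hexahydropyrimidin-1-yl]-2-(6-bromo-1H-indol-3-yl)ethane-1,2-dione (racemic at ring C2, not isolated) | NCCCCN1CCCN(C1c1ccccc1O)C(=O)C(=O)c1c[nH]c2cc(Br)ccc12 | intermediate
9 | didemnidine B, N-{3-[(4-aminobutyl)amino]propyl}-2-(6-bromo-1H-indol-3-yl)-2-oxoacetamide (achiral) | NCCCCNCCCNC(=O)C(=O)c1c[nH]c2cc(Br)ccc12 | target

## Totals and risks
Total step count: 3. Longest linear sequence: 3 (1 → 3 → 5 → 9).

**Highest risk, step 3 (the proposed new step).**
- N8 could be acylated by direct aminolysis or through a short-lived carbinolamine at the aldehyde.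
- The activated α-keto aryl ester could solvolyse in the buffer.
- The ring form 7 could be too sparsely populated for the acyl shift to compete.

The fallback replaces template control with protecting-group control and uses only known chemistry. It sets out from 3 and comes back at 9. Acid chloride 3 is coupled (Et3N, THF/DMF, 0 °C to rt) with commercially available tert-butyl N-(3-aminopropyl)-N-[4-(tert-butoxycarbonylamino)butyl]carbamate F1, whose only free nitrogen is N1. This gives N4,N8-di-Boc-didemnidine B F2. Treatment with TFA/CH2Cl2 at rt followed by basification gives 9.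

**Second risk, step 2.**
- The hydrogen-bonded, electron-poor phenol of 4 may acylate sluggishly.
- The free aldehyde may make isolation of the water-sensitive ester messy.

The fallback masks the aldehyde during acylation. It sets out from 3 (together with 4) and comes back at 5. Aldehyde 4 is converted with HC(OMe)3 and catalytic TsOH in MeOH into 2-(dimethoxymethyl)phenol F3. F3 is acylated with 3 (Et3N, THF, 0 °C) to give 2-(dimethoxymethyl)phenyl 2-(6-bromo-1H-indol-3-yl)-2-oxoacetate F4. Brief treatment with TFA/H2O/CH2Cl2 unmasks the aldehyde to give 5.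

**Third risk, step 1.**
- The reaction could give incomplete conversion or some bis-indolyl diketone.
- The acid chloride could hydrolyse during filtration.

The fallback avoids the acid chloride altogether. It sets out from 1 and comes back at 5. Lewis-acid Friedel–Crafts acylation of 1 with methyl chlorooxoacetate (AlCl3, CH2Cl2, 0 °C to rt) gives methyl 2-(6-bromo-1H-indol-3-yl)-2-oxoacetate F5. LiOH in THF/H2O followed by acidification gives 2-(6-bromo-1H-indol-3-yl)-2-oxoacetic acid F6. Steglich esterification of F6 with 4 (EDC·HCl, catalytic DMAP, CH2Cl2/DMF) gives 5.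

## Further compounds
F1 | step 3 | tert-butyl N-(3-aminopropyl)-N-[4-(tert-butoxycarbonylamino)butyl]carbamate | NCCCN(CCCCNC(=O)OC(C)(C)C)C(=O)OC(C)(C)C
F2 | step 3 | N4,N8-di-Boc-didemnidine B | CC(C)(C)OC(=O)NCCCCN(CCCNC(=O)C(=O)c1c[nH]c2cc(Br)ccc12)C(=O)OC(C)(C)C
F3 | step 2 | 2-(dimethoxymethyl)phenol | COC(OC)c1ccccc1O
F4 | step 2 | 2-(dimethoxymethyl)phenyl 2-(6-bromo-1H-indol-3-yl)-2-oxoacetate | COC(OC)c1ccccc1OC(=O)C(=O)c1c[nH]c2cc(Br)ccc12
F5 | step 1 | methyl 2-(6-bromo-1H-indol-3-yl)-2-oxoacetate | COC(=O)C(=O)c1c[nH]c2cc(Br)ccc12
F6 | step 1 | 2-(6-bromo-1H-indol-3-yl)-2-oxoacetic acid | OC(=O)C(=O)c1c[nH]c2cc(Br)ccc12
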